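**Analysis of the target**

The target is a linear tridepside: three benzene rings joined by two aryl ester bonds and ending in a methyl ester, with ring A the 2-hydroxy-4-methoxy-6-methylbenzoyl end, ring B the middle ring and ring C the methyl ester ring, each numbered from its carboxyl-bearing C1. The carbonyl on C1 of ring A is bound to O4 of ring B, and the carbonyl on C1 of ring B to O4 of ring C. There is no stereocentre, so the problem is one of regiochemistry and chemoselectivity among oxygen functions. All three rings are 2,4-dioxygenated 6-methylbenzoates that differ only at oxygen: ring A has OH on C2 and OMe on C4, ring B has OH on C2 and an acyloxy group on C4, ring C has OMe on C2 and an acyloxy group on C4. The sensitive groups are the two aryl ester links, which are acyl donors towards alkoxides, hydroxide and amines and can fragment by an E1cB-type path once a phenoxide sits ortho or para to them. The main difficulty is that each depside carbonyl lies between an ortho oxygen substituent and an ortho methyl group, so classical esterification requires a weakly nucleophilic phenol to attack a 2,6-disubstituted benzoyl donor and needs the other hydroxyls protected. The strategy rests on ring A being a folded tetraketide: its C1–C6 bond and the oxygens on C2 and C4 are what an aldol closure of a 3,5,7-trioxooctanoyl chain (chain C2 onto chain C7) delivers, and that chain can be attached to O4 of ring B while its acyl carbon is still flanked only by a CH2 group. Ring B has the same latent pattern relative to O4 of ring C, so one reagent can serve twice.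

**Retrosynthetic reasoning**

15 to 14. The last bond cut is the O–CH3 bond on O4 of ring A. In 14 this is the only hydroxyl not hydrogen-bonded to an ortho ester carbonyl, so it is the most acidic and most accessible one and can be alkylated alone. Ring A can therefore be made with both oxygens free, which is how a polyketide-type cyclization delivers them. The forward step must methylate once under conditions too mild to open either aryl ester.

14 to 12. Ring A is opened at its C1–C6 bond, between the ester-bearing and the methyl-bearing carbon, and its three C–O units are read as ketones. This gives the open-chain aryl 3,5,7-trioxooctanoate 12, in which chain C2 becomes ring C1 and chain C7 becomes ring C6. Cutting the acyl–O4 bond instead would bring back the esterification of a 2,6-disubstituted benzoic acid with a poor phenol nucleophile. In 12 the ester carbonyl is flanked only by a methylene group, and the ortho substituents are built around it afterwards. The forward reaction must form this one C–C bond by aldol addition, eliminate the tertiary hydroxyl and enolize the two remaining ketones, faster than any substitution at the ester carbon that would release the ring B aryloxide.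

12 to 11 and 3. The acyl–oxygen bond between chain C1 and O4 of ring B is cut next. The acyl fragment is the acylketene 8, formed when 3 loses its ketal carbonyl component on heating; the nucleophile is the free 4-hydroxyl of 11. Ketene capture needs neither coupling agent nor base, and the chelated, flanked 2-hydroxyl of ring B should not compete, so 11 is used unprotected.

11 to 7 and 3. Ring B has the same oxygen and methyl pattern relative to O4 of ring C, so the same two cuts apply: the C1–C6 bond of ring B (aldol, via 10) and the acyl–O4(ring C) bond (capture of 8 by 7, giving 9). One reagent, 3, then builds both rings, and the aldol closure on an aryl ester is tested one stage before the key step.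

7 to 4. Ring C needs a methyl ether on the chelated O2 and a free O4, the reverse of what direct alkylation of 4 gives. O4 is therefore masked as a benzyl ether (5), O2 is methylated (6) and the benzyl group is removed (7). Three plain steps on a purchasable arene are preferred to a third ring construction.

3 to 1. The side chain of 3 is cut at the two C–C bonds next to its ketones, each formed by acylating a carbanion with an acetyl donor: the terminal carbon of the dianion of 2, and before that the γ-carbon of the dienolate of 1. Both operations are established for dioxinones and leave the masked β-keto acid intact until it is needed.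

**Alternatives that were turned down**

Alternative 1: Both bonds to the carbonyl carbon on C1 of ring B are cut, the one to ring B and the one to O4 of ring C, and that carbon is supplied by carbon monoxide A2.
- Forward: the aryl iodide A1 (ring B with iodine in place of its carboxyl carbon, a benzyl ether on O2 and the O2-benzylated ring A ester on O4), A2 and the phenol 7 would be coupled with Pd(OAc)2 and Xantphos and an amine base to give the dibenzyl ether A3 of the target; hydrogenolysis would finish.
- For: it is convergent. No phenol attacks a preformed hindered acyl donor, because the aroyl group is assembled on divalent palladium and leaves by reductive elimination. Ring A carries its O4-methyl from the start, and the end game is one clean deprotection.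
- Against: the iodine-bearing carbon is flanked by a benzyloxy and a methyl group, so CO insertion and especially C–O reductive elimination with an electron-poor aryloxide should be slow, which leaves room for hydrodeiodination. The phenoxide of 7 and the amine base at the required temperature can transesterify the aryl ester already in A1. A1 itself still needs one classical hindered esterification (ring A to ring B), an iodination that must distinguish the two ring positions next to the methyl group, and two benzyl groups.
- Comparison: it is stronger on convergence and on avoiding enolizable polyketone intermediates and aryloxide-expelling pathways. The chosen route offers instead that neither depside carbonyl is ever made on a hindered arene, that rings A and B need no protecting group and no transition metal, and that one reagent builds two rings in fewer steps.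

Alternative 2: Ring A is built on a finished ring B–ring C depside by a Danheiser benzannulation, with ring A cut into four carbons (C2, C5, C6, C1) of a diazo enone and two carbons (C3, C4) of an alkoxyalkyne.
- Forward: irradiation of the diazo enone A4 with methoxyethyne A5 should trigger a Wolff rearrangement to a vinylketene (C5–C6), a (2+2) cycloaddition (C2–C3, C4–C5), 4π opening of the cyclobutenone and 6π closure (C1–C2). Tautomerization then gives A6, the ring B benzyl ether of the target, and hydrogenolysis gives 15.
- For: the mechanism places OH on C2 and OMe on C4 directly, so no final selective methylation is needed; on this point it is stronger than the chosen route. The conditions are neutral and base-free, and the ester to ring B exists before the ortho substituents, as in the chosen route.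
- Against: A4 is a diazomethyl ketone conjugated to an enoate, prone to dipolar self-reaction, and must be made by diazo chemistry in the presence of two aryl esters. A5 is volatile, unstable and awkward to source. The ring B 2-hydroxyl must be benzylated because a free phenol would capture the ketene. UV irradiation of two aryl esters invites photo-Fries rearrangement, and a vinylketene with an ester on its terminal carbon is an electron-poor, poorly supported substrate for this annulation.
- Comparison: it saves the last step, but its precursor costs more steps and more hazardous reagents than 12, which comes from 11 in one operation with a reagent already in hand.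

Alternative 3: Ring B is built on ring C by cutting C1–C2 and C5–C6 of ring B, giving the but-2-ynoate A7 of phenol 7 and the bis(silyloxy) ketene acetal diene A8.
- Forward: a Diels–Alder reaction, then loss of methanol and the silyl groups on work-up, gives A9, which is identical with 11.
- For: the ester to ring C is made from an unhindered alkynoic acid, regiochemistry follows from the polarization of both partners, and no enolate that could expel an aryloxide is involved. On ester survival it is stronger than the ketene/aldol sequence of step 6.
- Against: a β-methyl ynoate is a sluggish dienophile, so temperatures are needed at which the diene degrades or transfers silyl groups. The aryl ynoate is also a Michael acceptor and an acyl donor, and A8 must be prepared and kept dry. Above all it delivers only ring B; ring A and its hindered ester remain unsolved and would need a second method.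
- Comparison: it takes two steps from 7 against one telescoped operation, and the chosen route reuses 3 for ring A. The cycloaddition is kept in reserve as a fallback for ring A.

Key step: step 8

**Route**

Remark: 3, 9 and 12 are drawn in the all-keto form but exist as mixtures of enol tautomers; 10 and 13 form as mixtures of stereoisomers and enols, which does not matter because both sp3 centres are lost on aromatization.

Step 1
Reactants: 1 2,2,6-trimethyl-4H-1,3-dioxin-4-one
Product: 2 2,2-dimethyl-6-(2-oxopropyl)-4H-1,3-dioxin-4-one
Conditions: LiN(SiMe3)2, THF, −78 °C; AcCl (0.5 equiv), −78 °C; aq. NH4Cl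
Reagents that add atoms: acetyl chloride, CC(Cl)=O
Why: Kinetic deprotonation of the 6-methyl group gives the dienolate, which is C-acylated at its γ-carbon (vinylogous Claisen-type acylation); two dienolates per acyl chloride are used because 2 is more acidic than 1 and quenches one of them.

Step 2
Reactants: 2 2,2-dimethyl-6-(2-oxopropyl)-4H-1,3-dioxin-4-one
Product: 3 6-(2,4-dioxopentyl)-2,2-dimethyl-4H-1,3-dioxin-4-one
Conditions: LiN(iPr)2 (2.5 equiv), THF, −78 °C; MeCON(OMe)Me, −78 to −20 °C; 1 M aq. HCl
Reagents that add atoms: N-methoxy-N-methylacetamide, CC(=O)N(C)OC
Why: Double deprotonation gives the dianion, whose terminal carbanion is the more nucleophilic site and adds to the N-methoxy-N-methyl amide; the chelated tetrahedral adduct persists until acidic work-up, so over-addition and proton transfer from the product are avoided (dianion Claisen-type acylation).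

Step 3
Reactants: 4 methyl 2,4-dihydroxy-6-methylbenzoate (methyl orsellinate)
Product: 5 methyl 4-(benzyloxy)-2-hydroxy-6-methylbenzoate
Conditions: BnBr (1.05 equiv), K2CO3, acetone, reflux
Reagents that add atoms: benzyl bromide, BrCc1ccccc1
Why: The 2-hydroxyl is held in a hydrogen bond to the ester carbonyl and is the less acidic and less nucleophilic one, so a carbonate base and one equivalent of halide should alkylate O4 only (Williamson ether synthesis).

Step 4
Reactants: 5 methyl 4-(benzyloxy)-2-hydroxy-6-methylbenzoate
Product: 6 methyl 4-(benzyloxy)-2-methoxy-6-methylbenzoate
Conditions: MeI (excess), K2CO3, DMF, 50 °C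
Reagents that add atoms: iodomethane, CI
Why: With O4 blocked, the chelated 2-hydroxyl is the only acidic site and is alkylated in a polar aprotic solvent with excess MeI and gentle warming (Williamson ether synthesis).

Step 5
Reactants: 6 methyl 4-(benzyloxy)-2-methoxy-6-methylbenzoate
Product: 7 methyl 4-hydroxy-2-methoxy-6-methylbenzoate
Conditions: H2 (1 atm), Pd/C, EtOAc, rt
Reagents that add atoms: none
Why: Catalytic hydrogenolysis cleaves the benzyl aryl ether and frees O4; methyl ester, methyl ether and arene are inert under these conditions.

Step 6
Reactants: 3 6-(2,4-dioxopentyl)-2,2-dimethyl-4H-1,3-dioxin-4-one; 7 methyl 4-hydroxy-2-methoxy-6-methylbenzoate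
Product: 11 methyl 4-[(2,4-dihydroxy-6-methylbenzoyl)oxy]-2-methoxy-6-methylbenzoate, via acylketene 8 (not isolated), via triketo ester 9 (not isolated), via aldol adduct 10 (not isolated)
Conditions: PhMe, 110 °C (3 added slowly to 7, slight excess of 7); then Et3N, CH2Cl2, rt; 1 M aq. HCl
Reagents that add atoms: none
Why: At 110 °C 3 loses acetone by retro-hetero-Diels–Alder fragmentation to acylketene 8, which the phenol 7 captures to give 9; slow addition keeps the ketene dilute so that capture outruns its self-cyclization. The amine then effects the same aldol closure, dehydration and enolization as in step 8 (via 10) and forms ring B (acylketene capture followed by biomimetic aldol aromatization).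

Step 7
Reactants: 3 6-(2,4-dioxopentyl)-2,2-dimethyl-4H-1,3-dioxin-4-one; 11 methyl 4-[(2,4-dihydroxy-6-methylbenzoyl)oxy]-2-methoxy-6-methylbenzoate
Product: 12 3-hydroxy-4-{[3-methoxy-4-(methoxycarbonyl)-5-methylphenoxy]carbonyl}-5-methylphenyl 3,5,7-trioxooctanoate
Conditions: PhMe, 110 °C (3 added slowly to 11, 1.2 equiv of 11); concentrate, crude used directly
Reagents that add atoms: none
Why: Heating 3 again releases acetone and the short-lived acylketene 8 described under step 6, and the free O4 hydroxyl of ring B should capture it, since the 2-hydroxyl is chelated to its own ester carbonyl and hindered; excess 11 and slow addition suppress a second acylation. This is thermal dioxinone fragmentation with capture of the ketene by a phenol; crude 12 is not exposed to silica, and unreacted 11 is removed after step 8.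

Step 8
Reactants: 12 3-hydroxy-4-{[3-methoxy-4-(methoxycarbonyl)-5-methylphenoxy]carbonyl}-5-methylphenyl 3,5,7-trioxooctanoate
Product: 14 methyl 4-({4-[(2,4-dihydroxy-6-methylbenzoyl)oxy]-2-hydroxy-6-methylbenzoyl}oxy)-2-methoxy-6-methylbenzoate, via aldol adduct 13 (not isolated)
Conditions: Et3N, CH2Cl2, 0 °C to rt; 1 M aq. HCl
Reagents that add atoms: none
Why: The amine reversibly deprotonates the 1,3-dicarbonyl methylenes of 12, and the C2 enolate (between ester and C3 ketone) adds to the C7 methyl ketone to close the six-membered carbocycle 13 in a 6-(enolendo)-exo-trig aldol addition. E1cB loss of the tertiary hydroxyl across C6–C7 and tautomerization of the C3 and C5 ketones then give the arene; one molecule of water is lost in all, and the acidic work-up completes the dehydration. The closest known reaction type is the biomimetic aldol aromatization of 3,5,7-trioxoalkanoate esters to resorcylates, applied here to an aryl ester. No stereocentre survives, since the two sp3 centres of 13 are erased on aromatization. The selectivity needed is aldol closure over the two substitutions at the ester carbon, Claisen attack from C6 and lactonization from the C5 enol oxygen, both of which would expel the ring B aryloxide. The aldol is favoured because C7 is the least hindered and most electrophilic carbonyl, while the ester carbonyl is deactivated by enolization of the β-keto ester; a weak tertiary amine in an aprotic solvent at or below room temperature keeps enolate concentrations low and supplies no external nucleophile. Aromatization makes the aldol path irreversible, whereas the aldol addition itself is reversible. The ester bond to ring B was made in step 7, before its carbonyl became flanked by OH and CH3, and the chelated hydroxyl of ring B and both older ester links are spectators.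

Step 9
Reactants: 14 methyl 4-({4-[(2,4-dihydroxy-6-methylbenzoyl)oxy]-2-hydroxy-6-methylbenzoyl}oxy)-2-methoxy-6-methylbenzoate
Product: 15 methyl 4-({2-hydroxy-4-[(2-hydroxy-4-methoxy-6-methylbenzoyl)oxy]-6-methylbenzoyl}oxy)-2-methoxy-6-methylbenzoate
Conditions: MeI (1.1 equiv), K2CO3 (1.1 equiv), dry acetone, rt
Reagents that add atoms: iodomethane, CI
Why: Of the three phenolic hydroxyls of 14 only O4 of ring A is not hydrogen-bonded to an ortho ester carbonyl; it is the most acidic and should be the only one alkylated by one equivalent of halide and carbonate at room temperature. Anhydrous conditions leave the aryl esters without a nucleophile (chemoselective Williamson O-methylation).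

**Compound list**

1 | 2,2,6-trimethyl-4H-1,3-dioxin-4-one | CC1=CC(=O)OC(C)(C)O1 | starting material
2 | 2,2-dimethyl-6-(2-oxopropyl)-4H-1,3-dioxin-4-one | CC(=O)CC1=CC(=O)OC(C)(C)O1 | intermediate
3 | 6-(2,4-dioxopentyl)-2,2-dimethyl-4H-1,3-dioxin-4-one | CC(=O)CC(=O)CC1=CC(=O)OC(C)(C)O1 | intermediate
4 | methyl 2,4-dihydroxy-6-methylbenzoate (methyl orsellinate) | COC(=O)c1c(C)cc(O)cc1O | starting material
5 | methyl 4-(benzyloxy)-2-hydroxy-6-methylbenzoate | COC(=O)c1c(C)cc(OCc2ccccc2)cc1O | intermediate
6 | methyl 4-(benzyloxy)-2-methoxy-6-methylbenzoate | COC(=O)c1c(C)cc(OCc2ccccc2)cc1OC | intermediate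
7 | methyl 4-hydroxy-2-methoxy-6-methylbenzoate | COC(=O)c1c(C)cc(O)cc1OC | intermediate
8 | oct-1-ene-1,3,5,7-tetrone (acylketene, formed in the flask from 3) | CC(=O)CC(=O)CC(=O)C=C=O | intermediate
9 | 3-methoxy-4-(methoxycarbonyl)-5-methylphenyl 3,5,7-trioxooctanoate (formed in the flask) | CC(=O)CC(=O)CC(=O)CC(=O)Oc1cc(C)c(C(=O)OC)c(OC)c1 | intermediate
10 | 3-methoxy-4-(methoxycarbonyl)-5-methylphenyl 2-hydroxy-2-methyl-4,6-dioxocyclohexane-1-carboxylate (stereoisomer mixture, formed in the flask) | CC1(O)CC(=O)CC(=O)C1C(=O)Oc1cc(C)c(C(=O)OC)c(OC)c1 | intermediate
11 | methyl 4-[(2,4-dihydroxy-6-methylbenzoyl)oxy]-2-methoxy-6-methylbenzoate | COC(=O)c1c(C)cc(OC(=O)c2c(C)cc(O)cc2O)cc1OC | intermediate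
12 | 3-hydroxy-4-{[3-methoxy-4-(methoxycarbonyl)-5-methylphenoxy]carbonyl}-5-methylphenyl 3,5,7-trioxooctanoate | CC(=O)CC(=O)CC(=O)CC(=O)Oc1cc(C)c(C(=O)Oc2cc(C)c(C(=O)OC)c(OC)c2)c(O)c1 | intermediate
13 | 3-hydroxy-4-{[3-methoxy-4-(methoxycarbonyl)-5-methylphenoxy]carbonyl}-5-methylphenyl 2-hydroxy-2-methyl-4,6-dioxocyclohexane-1-carboxylate (stereoisomer mixture, formed in the flask) | CC1(O)CC(=O)CC(=O)C1C(=O)Oc1cc(C)c(C(=O)Oc2cc(C)c(C(=O)OC)c(OC)c2)c(O)c1 | intermediate
14 | methyl 4-({4-[(2,4-dihydroxy-6-methylbenzoyl)oxy]-2-hydroxy-6-methylbenzoyl}oxy)-2-methoxy-6-methylbenzoate | Cc1cc(O)cc(O)c1C(=O)Oc1cc(C)c(C(=O)Oc2cc(C)c(C(=O)OC)c(OC)c2)c(O)c1 | intermediate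
15 | methyl 4-({2-hydroxy-4-[(2-hydroxy-4-methoxy-6-methylbenzoyl)oxy]-6-methylbenzoyl}oxy)-2-methoxy-6-methylbenzoate | COC(=O)c1c(C)cc(OC(=O)c2c(C)cc(OC(=O)c3c(C)cc(OC)cc3O)cc2O)cc1OC | target

**Step count and least certain steps**

Total step count: 9. Longest linear sequence: 7 steps (steps 3 to 9, from 4 through 5, 6, 7, 11, 12 and 14 to 15); the branch from 1 (steps 1 and 2) joins at steps 6 and 7.

Step 8 (key step). The most likely failure is acyl substitution at the chain's ester carbon, by Claisen-type C-acylation from C6 or by lactonization from the C5 enol oxygen, with expulsion of the ring B aryloxide. An aryloxide is a much better leaving group than the alkoxides on which this aromatization is best established. Incomplete dehydration of the aldol adduct is a lesser concern. The fallback gives up ring construction on the ester and returns to classical depside assembly, setting out from 4 and 11. Exhaustive benzylation of 4 (BnBr, K2CO3, DMF, 60 °C) would give methyl 2,4-bis(benzyloxy)-6-methylbenzoate F1. Saponification of this hindered ester (KOH, DMSO/H2O, 90 °C) would give 2,4-bis(benzyloxy)-6-methylbenzoic acid F2. Activation of F2 with trifluoroacetic anhydride in PhMe at rt in the presence of 11 should acylate the unchelated O4 of ring B to give methyl 4-[(4-{[2,4-bis(benzyloxy)-6-methylbenzoyl]oxy}-2-hydroxy-6-methylbenzoyl)oxy]-2-methoxy-6-methylbenzoate F3. Hydrogenolysis (H2, Pd/C, EtOAc) would then rejoin the route at 14.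

Step 7. The electron-poor phenol may capture the acylketene too slowly, so that the ketene is consumed by attack of its own enol oxygen, and prolonged heating can revert the aryl β-keto ester to ketene and phenol. Acylation of a second hydroxyl is a smaller risk. The fallback builds ring A by cycloaddition instead of ketene capture and aldol closure, setting out from 11. O4-acylation with but-2-ynoic acid (N,N'-diisopropylcarbodiimide, cat. DMAP, CH2Cl2, 0 °C) would give methyl 4-{[4-(but-2-ynoyloxy)-2-hydroxy-6-methylbenzoyl]oxy}-2-methoxy-6-methylbenzoate F4. A Diels–Alder reaction of F4 with excess diene A8 (PhMe, 110 °C), then dilute acid to remove methanol and the silyl groups, should give 14 directly, bypassing 12 and step 8. This is expected to be less efficient than the main line but is mechanistically independent of it.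

Step 6. The same two processes as in steps 7 and 8 apply on the simpler phenol 7: slow ketene capture with loss of the ketene to self-cyclization, and substitution at the aryl ester carbon during base treatment. The fallback is classical esterification, setting out from 4 and 7. Benzylation of 4 to methyl 2,4-bis(benzyloxy)-6-methylbenzoate F1 and saponification to 2,4-bis(benzyloxy)-6-methylbenzoic acid F2 would be carried out as described under step 8. Trifluoroacetic anhydride in PhMe would then join F2 and 7 to give methyl 4-{[2,4-bis(benzyloxy)-6-methylbenzoyl]oxy}-2-methoxy-6-methylbenzoate F5, and hydrogenolysis (H2, Pd/C, EtOAc) would rejoin the route at 11.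

Step 2. Proton transfer between the dianion and the acidic product, O-acylation, or attack of the amide base on the dioxinone carbonyl could hold conversion low. The fallback replaces strong-base dianion chemistry by soft enolization and sets out from 1. Acylation of the dienolate of 1 (LiN(SiMe3)2, THF, −78 °C) with allyl 3-chloro-3-oxopropanoate would give allyl 4-(2,2-dimethyl-4-oxo-4H-1,3-dioxin-6-yl)-3-oxobutanoate F6. C-Acetylation at its doubly activated methylene (MgCl2, pyridine, AcCl, CH2Cl2, 0 °C) would give allyl 2-acetyl-4-(2,2-dimethyl-4-oxo-4H-1,3-dioxin-6-yl)-3-oxobutanoate F7. Deallylation with Pd(PPh3)4 (zerovalent palladium) and morpholine in THF, with spontaneous decarboxylation, would rejoin the route at 3.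

**Further compounds**

F1 | step 8 | methyl 2,4-bis(benzyloxy)-6-methylbenzoate | COC(=O)c1c(C)cc(OCc2ccccc2)cc1OCc1ccccc1
F2 | step 8 | 2,4-bis(benzyloxy)-6-methylbenzoic acid | Cc1cc(OCc2ccccc2)cc(OCc2ccccc2)c1C(=O)O
F3 | step 8 | methyl 4-[(4-{[2,4-bis(benzyloxy)-6-methylbenzoyl]oxy}-2-hydroxy-6-methylbenzoyl)oxy]-2-methoxy-6-methylbenzoate | COC(=O)c1c(C)cc(OC(=O)c2c(C)cc(OC(=O)c3c(C)cc(OCc4ccccc4)cc3OCc3ccccc3)cc2O)cc1OC
F4 | step 7 | methyl 4-{[4-(but-2-ynoyloxy)-2-hydroxy-6-methylbenzoyl]oxy}-2-methoxy-6-methylbenzoate | CC#CC(=O)Oc1cc(C)c(C(=O)Oc2cc(C)c(C(=O)OC)c(OC)c2)c(O)c1
F5 | step 6 | methyl 4-{[2,4-bis(benzyloxy)-6-methylbenzoyl]oxy}-2-methoxy-6-methylbenzoate | COC(=O)c1c(C)cc(OC(=O)c2c(C)cc(OCc3ccccc3)cc2OCc2ccccc2)cc1OC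
F6 | step 2 | allyl 4-(2,2-dimethyl-4-oxo-4H-1,3-dioxin-6-yl)-3-oxobutanoate | C=CCOC(=O)CC(=O)CC1=CC(=O)OC(C)(C)O1
F7 | step 2 | allyl 2-acetyl-4-(2,2-dimethyl-4-oxo-4H-1,3-dioxin-6-yl)-3-oxobutanoate | C=CCOC(=O)C(C(C)=O)C(=O)CC1=CC(=O)OC(C)(C)O1
A1 | alternative 1 | 3-(benzyloxy)-4-iodo-5-methylphenyl 2-(benzyloxy)-4-methoxy-6-methylbenzoate | Cc1cc(OC)cc(OCc2ccccc2)c1C(=O)Oc1cc(C)c(I)c(OCc2ccccc2)c1
A2 | alternative 1 | carbon monoxide | [C-]#[O+]
A3 | alternative 1 | methyl 4-({2-(benzyloxy)-4-[(2-(benzyloxy)-4-methoxy-6-methylbenzoyl)oxy]-6-methylbenzoyl}oxy)-2-methoxy-6-methylbenzoate | COC(=O)c1c(C)cc(OC(=O)c2c(C)cc(OC(=O)c3c(C)cc(OC)cc3OCc3ccccc3)cc2OCc2ccccc2)cc1OC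
A4 | alternative 2 | 3-(benzyloxy)-4-{[3-methoxy-4-(methoxycarbonyl)-5-methylphenoxy]carbonyl}-5-methylphenyl (2E)-5-diazo-3-methyl-4-oxopent-2-enoate | [N-]=[N+]=CC(=O)/C(C)=C/C(=O)Oc1cc(C)c(C(=O)Oc2cc(C)c(C(=O)OC)c(OC)c2)c(OCc2ccccc2)c1
A5 | alternative 2 | methoxyethyne | COC#C
A6 | alternative 2 | methyl 4-({2-(benzyloxy)-4-[(2-hydroxy-4-methoxy-6-methylbenzoyl)oxy]-6-methylbenzoyl}oxy)-2-methoxy-6-methylbenzoate | COC(=O)c1c(C)cc(OC(=O)c2c(C)cc(OC(=O)c3c(C)cc(OC)cc3O)cc2OCc2ccccc2)cc1OC
A7 | alternative 3 | 3-methoxy-4-(methoxycarbonyl)-5-methylphenyl but-2-ynoate | CC#CC(=O)Oc1cc(C)c(C(=O)OC)c(OC)c1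
A8 | alternative 3 | 1-methoxy-1,3-bis(trimethylsilyloxy)buta-1,3-diene (double-bond geometry not defined) | COC(O[Si](C)(C)C)=CC(=C)O[Si](C)(C)C
A9 | alternative 3 | methyl 4-[(2,4-dihydroxy-6-methylbenzoyl)oxy]-2-methoxy-6-methylbenzoate (identical with 11) | COC(=O)c1c(C)cc(OC(=O)c2c(C)cc(O)cc2O)cc1OC
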